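## Retrosynthetic overview

1. The 3,4-dihydroisoquinoline C=N ring is closed last: acid removes every Boc and MOM group and the freed amine condenses onto a masked aryl methyl ketone. The tetrahydroisoquinoline (THIQ) ring is already in place.
2. The central 6′–6″ bond comes from a new silicon-tethered dehydrogenative hetero-coupling of two different naphthol "monomers" (half A and half B).
3. Each 5,8′ biaryl axis is made by Suzuki coupling of a 5-bromo-isoquinoline unit with one common naphthyl boronate, which is built by Stobbe benzannulation.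
4. Both isoquinoline units come from orsellinate-type arenes: lateral lithiation and addition to a chiral sulfinyl acetaldimine sets C3 (R); a trans-selective imine reduction sets C1 (R) of the THIQ.
5. Ring order: naphthalene → lactam (half A) and THIQ (half B) → biaryl axes → 6′,6″ bond → dihydroisoquinoline ring.

Assumption: the SMILES fixes only the three stereocentres (all R) and not the two configurationally stable 5,8′ axes, so I target the P,P-atropisomer (P = positive C6–C5–C8′–C8a′ torsion) and carry the P isomer forward after each Suzuki step; the M isomers come from the same steps. The central 6′,6″ axis rotates freely.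

## Route

### Common naphthyl boronate

**Step 1**
Reactants: 1, 2-bromo-5-hydroxybenzaldehyde
Product: 2, 5-(benzyloxy)-2-bromobenzaldehyde
Conditions: BnBr, K2CO3, DMF, rt
Reagents that add atoms: benzyl bromide, BrCc1ccccc1
Why: Williamson etherification of the only phenol; benzyl can later be removed by hydrogenolysis without touching MOM or Boc groups.

**Step 2**
Reactants: 2; 3, diethyl succinate
Product: 4, (E)-4-[5-(benzyloxy)-2-bromophenyl]-3-(ethoxycarbonyl)but-3-enoic acid
Conditions: t-BuOK, t-BuOH, 80 °C; then H3O+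
Reagents that add atoms: none
Why: Stobbe condensation of a non-enolisable aldehyde gives the half-ester with the aryl group cis to CH2CO2H, as needed for ring closure.

**Step 3**
Reactants: 4
Product: 5, ethyl 4-acetoxy-5-(benzyloxy)-8-bromo-2-naphthoate
Conditions: Ac2O, NaOAc, 140 °C
Reagents that add atoms: acetic anhydride, CC(=O)OC(C)=O
Why: Intramolecular Friedel–Crafts acylation via the mixed anhydride, then enol acetylation; the only free ortho position is the one next to OBn, so the regiochemistry is fixed.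

**Step 4**
Reactants: 5
Product: 6, ethyl 5-(benzyloxy)-8-bromo-4-methoxy-2-naphthoate
Conditions: NaOEt, EtOH, 0 °C; then MeI, K2CO3, DMF, rt
Reagents that add atoms: iodomethane, CI
Why: Ethanolysis of the aryl acetate (no ester scrambling in EtOH) followed by O-methylation of the naphthol installs the 4′-OMe.

**Step 5**
Reactants: 6
Product: 7, [5-(benzyloxy)-8-bromo-4-methoxynaphthalen-2-yl]methanol
Conditions: DIBAL-H, CH2Cl2, −78 → 0 °C
Reagents that add atoms: none
Why: Hydride reduction of the ester to the benzylic alcohol; the aryl bromide and ethers are inert at this temperature.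

**Step 6**
Reactants: 7
Product: 8, 4-(benzyloxy)-1-bromo-5-methoxy-7-methylnaphthalene
Conditions: CBr4, PPh3, CH2Cl2, 0 °C; then LiBHEt3, THF, 0 °C
Reagents that add atoms: none
Why: Appel bromination then SN2 hydride displacement converts CH2OH to CH3 (the 2′-methyl); the benzylic bromide is far more reactive than the aryl bromide.

**Step 7**
Reactants: 8
Product: 9, 2-[4-(benzyloxy)-5-methoxy-7-methylnaphthalen-1-yl]-4,4,5,5-tetramethyl-1,3,2-dioxaborolane
Conditions: n-BuLi, THF, −78 °C; then i-PrOBpin, −78 °C → rt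
Reagents that add atoms: 2-isopropoxy-4,4,5,5-tetramethyl-1,3,2-dioxaborolane, CC(C)OB1OC(C)(C)C(C)(C)O1
Why: Fast Br–Li exchange at −78 °C and borate trapping give the pinacol boronate used for both halves.

### Chiral imine

**Step 8**
Reactants: 10, 2-methylpropane-2-sulfinamide (one enantiomer); 11, acetaldehyde
Product: 12, (E)-N-ethylidene-2-methylpropane-2-sulfinamide
Conditions: anhydrous CuSO4, CH2Cl2, rt
Reagents that add atoms: none
Why: Dehydrative condensation gives the Ellman sulfinyl aldimine with the sulfur configuration unchanged.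

### Half A (masked dihydroisoquinoline)

**Step 9**
Reactants: 13, methyl 2,4-dihydroxy-6-methylbenzoate (methyl orsellinate)
Product: 14, methyl 2-hydroxy-4-(methoxymethoxy)-6-methylbenzoate
Conditions: MOMCl (1.1 equiv), i-Pr2NEt, CH2Cl2, 0 °C
Reagents that add atoms: chloromethyl methyl ether, COCCl
Why: Selective Williamson-type alkylation of the free 4-OH; the 2-OH is deactivated by its hydrogen bond to the ester, which differentiates the future 6-O and 8-O.

**Step 10**
Reactants: 14
Product: 15, methyl 2-methoxy-4-(methoxymethoxy)-6-methylbenzoate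
Conditions: MeI, K2CO3, DMF, 50 °C
Reagents that add atoms: iodomethane, CI
Why: O-methylation of the remaining chelated phenol gives the future 8-OMe.

**Step 11**
Reactants: 15; 12
Product: 16, methyl 2-{(2R)-2-[(tert-butylsulfinyl)amino]propyl}-6-methoxy-4-(methoxymethoxy)benzoate
Conditions: LDA, THF, −78 °C; then 12, −78 °C; AcOH quench
Reagents that add atoms: none
Why: Lateral (benzylic) lithiation of the o-toluate and 1,2-addition to the sulfinyl imine through a Li-chelated chair transition state delivers the benzyl carbon to the Si face of the imine, used as the antipode that gives the (R)-amine carbon (future C3); the minor diastereomer is removed by chromatography.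

**Step 12**
Reactants: 16
Product: 17, (3R)-8-methoxy-6-(methoxymethoxy)-3-methyl-3,4-dihydroisoquinolin-1(2H)-one
Conditions: 4 M HCl/dioxane (2 equiv), MeOH, 0 °C, 30 min; then K2CO3, MeOH, 60 °C
Reagents that add atoms: none
Why: Brief acid cleaves the N-sulfinyl group much faster than an aryl MOM ether, and the free amine then lactamises onto the ortho ester (6-membered ring); C3 is not involved.

**Step 13**
Reactants: 17
Product: 18, (3R)-5-bromo-8-methoxy-6-(methoxymethoxy)-3-methyl-3,4-dihydroisoquinolin-1(2H)-one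
Conditions: NBS, MeCN, 0 °C
Reagents that add atoms: N-bromosuccinimide, O=C1CCC(=O)N1Br
Why: Electrophilic aromatic bromination goes to C5 (para to 8-OMe, ortho to 6-OMOM) and not to C7, which is flanked by two alkoxy groups.

**Step 14**
Reactants: 18; 9
Product: 19, (3R,5P)-5-[4-(benzyloxy)-5-methoxy-7-methylnaphthalen-1-yl]-8-methoxy-6-(methoxymethoxy)-3-methyl-3,4-dihydroisoquinolin-1(2H)-one
Conditions: Pd(OAc)2, SPhos, K3PO4, toluene/H2O, 90 °C; chromatographic separation of atropisomers
Reagents that add atoms: none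
Why: Suzuki–Miyaura coupling with a bulky biarylphosphine forms the tri-ortho-substituted axis; the two configurationally stable atropisomers are diastereomers because of C3, so they are separable, and P is kept (assigned by NOE/CD).

**Step 15**
Reactants: 19
Product: 20, tert-butyl (3R,5P)-5-[4-(benzyloxy)-5-methoxy-7-methylnaphthalen-1-yl]-8-methoxy-6-(methoxymethoxy)-3-methyl-1-oxo-3,4-dihydroisoquinoline-2(1H)-carboxylate
Conditions: Boc2O, DMAP, MeCN, rt
Reagents that add atoms: di-tert-butyl dicarbonate, CC(C)(C)OC(=O)OC(=O)OC(C)(C)C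
Why: DMAP-catalysed N-acylation turns the lactam into an imide-like N-Boc lactam that is activated for ring opening.

**Step 16**
Reactants: 20
Product: 21, tert-butyl N-[(2R)-1-{2-acetyl-6-[(P)-4-(benzyloxy)-5-methoxy-7-methylnaphthalen-1-yl]-3-methoxy-5-(methoxymethoxy)phenyl}propan-2-yl]carbamate
Conditions: MeMgBr (1.5 equiv), THF, −78 → −20 °C
Reagents that add atoms: methylmagnesium bromide, C[Mg]Br
Why: Grignard addition to the ring carbonyl of the N-Boc lactam and collapse of the tetrahedral intermediate give the Boc-amino methyl ketone (C1 and its methyl); the 2,6-disubstituted ketone resists a second addition.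

**Step 17**
Reactants: 21
Product: 22, tert-butyl N-[(2R)-1-{2-acetyl-6-[(P)-4-hydroxy-5-methoxy-7-methylnaphthalen-1-yl]-3-methoxy-5-(methoxymethoxy)phenyl}propan-2-yl]carbamate (naphthol A)
Conditions: H2 (1 atm), 10% Pd/C, EtOAc, rt
Reagents that add atoms: none
Why: Hydrogenolysis removes only the benzyl ether; the hindered, twisted aryl ketone, MOM and Boc groups survive.

### Half B (tetrahydroisoquinoline)

**Step 18**
Reactants: 23, 2,4-dihydroxy-6-methylbenzaldehyde
Product: 24, 2,4-bis(methoxymethoxy)-6-methylbenzaldehyde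
Conditions: NaH, MOMCl (2.5 equiv), DMF, 0 °C → rt
Reagents that add atoms: chloromethyl methyl ether, COCCl
Why: Double Williamson alkylation; NaH is needed for the chelated 2-OH.

**Step 19**
Reactants: 24
Product: 25, 2,4-bis(methoxymethoxy)-6-methylbenzonitrile
Conditions: I2, 28% aq NH3, THF, rt
Reagents that add atoms: ammonia, N
Why: Oxidative conversion of the aldehyde to the nitrile (aldimine, N-iodoimine, then HI loss) under basic conditions that MOM ethers tolerate.

**Step 20**
Reactants: 25; 12
Product: 26, N-{(2R)-1-[2-cyano-3,5-bis(methoxymethoxy)phenyl]propan-2-yl}-2-methylpropane-2-sulfinamide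
Conditions: LDA, THF, −78 °C; then 12, −78 °C; AcOH quench
Reagents that add atoms: none
Why: Lateral lithiation of the o-tolunitrile and chelate-controlled 1,2-addition to the sulfinyl imine (the antipode that furnishes (2R)-26) set C3 as R by the same facial selectivity as in Step 11.

**Step 21**
Reactants: 26
Product: 27, (3R)-6,8-bis(methoxymethoxy)-1,3-dimethyl-3,4-dihydroisoquinoline
Conditions: MeLi (3.5 equiv), THF, −78 → 0 °C; then HCl/dioxane–MeOH, 0 °C, 30 min; aq NaHCO3
Reagents that add atoms: methyllithium, [Li]C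
Why: MeLi adds to the nitrile to give the methyl ketimine, and brief acid removes the sulfinyl group so the amine closes by intramolecular transimination (loss of NH3) to the cyclic imine.

**Step 22**
Reactants: 27
Product: 28, (1R,3R)-6,8-bis(methoxymethoxy)-1,3-dimethyl-1,2,3,4-tetrahydroisoquinoline
Conditions: LiAlH4, AlMe3, THF, −78 → −20 °C
Reagents that add atoms: none
Why: Hydride reduction of the AlMe3-complexed imine is the established 1,3-trans-selective protocol for this ring system and sets C1 as R; the minor cis isomer is removed by chromatography.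

**Step 23**
Reactants: 28
Product: 29, tert-butyl (1R,3R)-6,8-bis(methoxymethoxy)-1,3-dimethyl-3,4-dihydroisoquinoline-2(1H)-carboxylate
Conditions: Boc2O (3 equiv), i-Pr2NEt, dioxane, 80 °C
Reagents that add atoms: di-tert-butyl dicarbonate, CC(C)(C)OC(=O)OC(=O)OC(C)(C)C
Why: Carbamate formation on the hindered secondary amine under forcing conditions protects nitrogen from NBS and from the later oxidant.

**Step 24**
Reactants: 29
Product: 30, tert-butyl (1R,3R)-5-bromo-6,8-bis(methoxymethoxy)-1,3-dimethyl-3,4-dihydroisoquinoline-2(1H)-carboxylate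
Conditions: NBS, MeCN, −20 → 0 °C
Reagents that add atoms: N-bromosuccinimide, O=C1CCC(=O)N1Br
Why: Electrophilic aromatic bromination at C5 (ortho/para to the two alkoxy groups), which is less hindered than C7 between them.

**Step 25**
Reactants: 30; 9
Product: 31, tert-butyl (1R,3R,5P)-5-[4-(benzyloxy)-5-methoxy-7-methylnaphthalen-1-yl]-6,8-bis(methoxymethoxy)-1,3-dimethyl-3,4-dihydroisoquinoline-2(1H)-carboxylate
Conditions: Pd(OAc)2, SPhos, K3PO4, toluene/H2O, 90 °C; chromatographic separation of atropisomers
Reagents that add atoms: none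
Why: Suzuki–Miyaura coupling as in Step 14; the atropo-diastereomers are separated and P is kept.

**Step 26**
Reactants: 31
Product: 32, tert-butyl (1R,3R,5P)-5-(4-hydroxy-5-methoxy-7-methylnaphthalen-1-yl)-6,8-bis(methoxymethoxy)-1,3-dimethyl-3,4-dihydroisoquinoline-2(1H)-carboxylate (naphthol B)
Conditions: H2 (1 atm), 10% Pd/C, EtOAc/MeOH, rt
Reagents that add atoms: none
Why: Hydrogenolysis of the benzyl ether frees the 5″-OH; Boc and MOM groups are untouched.

### Union and endgame

**Step 27**
Reactants: 32; 22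
Product: 33, unsymmetrical bis(aryloxy)diisopropylsilane in which Si(i-Pr)2 bridges the naphthol oxygen of 32 (O-5″) and that of 22 (O-5′)
Conditions: 32, i-Pr2SiCl2 (5 equiv), imidazole, CH2Cl2, 0 °C → rt; evaporate excess silane; then 22, imidazole, DMAP, DMF, rt
Reagents that add atoms: dichlorodiisopropylsilane, CC(C)[Si](Cl)(Cl)C(C)C
Why: Sequential silyl ether formation (excess dichlorosilane gives the mono-aryloxy chlorosilane, which then captures the second naphthol) assembles the hetero pair exclusively; no other OH or basic NH is present.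

**Step 28**
Reactants: 33
Product: 34, 6′,6″-bonded binaphthyl whose 5′- and 5″-oxygens are joined by Si(i-Pr)2 (seven-membered dioxasilepine); all other groups as in 33
Conditions: PhI(OCOCF3)2 (1.1 equiv), 2,6-di-tert-butylpyridine, HFIP/CH2Cl2 (3:1), 1 mM, −30 °C; aq Na2S2O3
Reagents that add atoms: none
Why: Proposed new method: silicon-tethered dehydrogenative hetero-coupling of two different 1-naphthols, in which single-electron oxidation of a silyloxy-methoxynaphthalene in HFIP gives an arene radical cation that is trapped by the ortho carbon (C6) of the second naphthyl held by the O–Si–O tether (7-membered closure; para positions are blocked by the isoquinoline aryls and each peri-OMe turns the silyl ether toward C6), and a second oxidation with loss of 2 H+ rearomatises, so only the A–B dimer can form and high dilution suppresses intermolecular coupling; the closest known reaction types are hypervalent-iodine intramolecular oxidative biaryl coupling of tethered aryl ethers and the Ag2O ortho–ortho homodimerisation of 4-aryl-1-naphthols.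

**Step 29**
Reactants: 34
Product: 35, 6′,6″-binaphthalene-5′,5″-diol heterodimer (half A: Boc-amino ketone, 6-OMOM, 8-OMe; half B: N-Boc-(1R,3R)-THIQ, 6,8-bis-OMOM; both axes P)
Conditions: TBAF/AcOH (1:1), THF, 0 °C, degassed
Reagents that add atoms: none
Why: Buffered fluoride cleaves both Si–O bonds while MOM, Boc and the ketone are untouched; buffering and exclusion of air prevent oxidation of the binaphthol to the diphenoquinone.

**Step 30**
Reactants: 35
Product: 36, michellamine F
Conditions: 3 M HCl in MeOH, rt → 40 °C; then aq NaHCO3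
Reagents that add atoms: none
Why: Acid removes the three MOM ethers and both Boc groups, and the liberated primary amine condenses with the ortho acetyl group (6-membered cyclic imine formation) to give the 1-methyl-3,4-dihydroisoquinoline; no stereocentre is touched.

## Compound list

Axial descriptors (P) are given in the names; SMILES carry the stereocentres only. Sulfur stereochemistry is not shown for 10, 12, 16 and 26.

1 | 2-bromo-5-hydroxybenzaldehyde | O=Cc1cc(O)ccc1Br | starting material
2 | 5-(benzyloxy)-2-bromobenzaldehyde | O=Cc1cc(OCc2ccccc2)ccc1Br | intermediate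
3 | diethyl succinate | CCOC(=O)CCC(=O)OCC | starting material
4 | (E)-4-[5-(benzyloxy)-2-bromophenyl]-3-(ethoxycarbonyl)but-3-enoic acid | CCOC(=O)/C(CC(=O)O)=C/c1cc(OCc2ccccc2)ccc1Br | intermediate
5 | ethyl 4-acetoxy-5-(benzyloxy)-8-bromo-2-naphthoate | CCOC(=O)c1cc(OC(C)=O)c2c(OCc3ccccc3)ccc(Br)c2c1 | intermediate
6 | ethyl 5-(benzyloxy)-8-bromo-4-methoxy-2-naphthoate | CCOC(=O)c1cc(OC)c2c(OCc3ccccc3)ccc(Br)c2c1 | intermediate
7 | [5-(benzyloxy)-8-bromo-4-methoxynaphthalen-2-yl]methanol | OCc1cc(OC)c2c(OCc3ccccc3)ccc(Br)c2c1 | intermediate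
8 | 4-(benzyloxy)-1-bromo-5-methoxy-7-methylnaphthalene | Cc1cc(OC)c2c(OCc3ccccc3)ccc(Br)c2c1 | intermediate
9 | 2-[4-(benzyloxy)-5-methoxy-7-methylnaphthalen-1-yl]-4,4,5,5-tetramethyl-1,3,2-dioxaborolane | Cc1cc(OC)c2c(OCc3ccccc3)ccc(B3OC(C)(C)C(C)(C)O3)c2c1 | intermediate
10 | 2-methylpropane-2-sulfinamide (one enantiomer) | CC(C)(C)S(=O)N | starting material
11 | acetaldehyde | CC=O | starting material
12 | (E)-N-ethylidene-2-methylpropane-2-sulfinamide | CC(C)(C)S(=O)/N=C/C | intermediate
13 | methyl 2,4-dihydroxy-6-methylbenzoate | COC(=O)c1c(C)cc(O)cc1O | starting material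
14 | methyl 2-hydroxy-4-(methoxymethoxy)-6-methylbenzoate | COCOc1cc(C)c(C(=O)OC)c(O)c1 | intermediate
15 | methyl 2-methoxy-4-(methoxymethoxy)-6-methylbenzoate | COCOc1cc(C)c(C(=O)OC)c(OC)c1 | intermediate
16 | methyl 2-{(2R)-2-[(tert-butylsulfinyl)amino]propyl}-6-methoxy-4-(methoxymethoxy)benzoate | COCOc1cc(C[C@@H](C)NS(=O)C(C)(C)C)c(C(=O)OC)c(OC)c1 | intermediate
17 | (3R)-8-methoxy-6-(methoxymethoxy)-3-methyl-3,4-dihydroisoquinolin-1(2H)-one | COCOc1cc(OC)c2C(=O)N[C@H](C)Cc2c1 | intermediate
18 | (3R)-5-bromo-8-methoxy-6-(methoxymethoxy)-3-methyl-3,4-dihydroisoquinolin-1(2H)-one | COCOc1cc(OC)c2C(=O)N[C@H](C)Cc2c1Br | intermediate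
19 | (3R,5P)-5-[4-(benzyloxy)-5-methoxy-7-methylnaphthalen-1-yl]-8-methoxy-6-(methoxymethoxy)-3-methyl-3,4-dihydroisoquinolin-1(2H)-one | COCOc1cc(OC)c2C(=O)N[C@H](C)Cc2c1-c1ccc(OCc2ccccc2)c2c(OC)cc(C)cc12 | intermediate
20 | N-Boc derivative of 19 (tert-butyl 1-oxo-3,4-dihydroisoquinoline-2(1H)-carboxylate; 3R, P) | COCOc1cc(OC)c2C(=O)N(C(=O)OC(C)(C)C)[C@H](C)Cc2c1-c1ccc(OCc2ccccc2)c2c(OC)cc(C)cc12 | intermediate
21 | tert-butyl N-[(2R)-1-{2-acetyl-6-[(P)-4-(benzyloxy)-5-methoxy-7-methylnaphthalen-1-yl]-3-methoxy-5-(methoxymethoxy)phenyl}propan-2-yl]carbamate | COCOc1cc(OC)c(C(C)=O)c(C[C@@H](C)NC(=O)OC(C)(C)C)c1-c1ccc(OCc2ccccc2)c2c(OC)cc(C)cc12 | intermediate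
22 | naphthol A: tert-butyl N-[(2R)-1-{2-acetyl-6-[(P)-4-hydroxy-5-methoxy-7-methylnaphthalen-1-yl]-3-methoxy-5-(methoxymethoxy)phenyl}propan-2-yl]carbamate | COCOc1cc(OC)c(C(C)=O)c(C[C@@H](C)NC(=O)OC(C)(C)C)c1-c1ccc(O)c2c(OC)cc(C)cc12 | intermediate
23 | 2,4-dihydroxy-6-methylbenzaldehyde | Cc1cc(O)cc(O)c1C=O | starting material
24 | 2,4-bis(methoxymethoxy)-6-methylbenzaldehyde | COCOc1cc(C)c(C=O)c(OCOC)c1 | intermediate
25 | 2,4-bis(methoxymethoxy)-6-methylbenzonitrile | COCOc1cc(C)c(C#N)c(OCOC)c1 | intermediate
26 | N-{(2R)-1-[2-cyano-3,5-bis(methoxymethoxy)phenyl]propan-2-yl}-2-methylpropane-2-sulfinamide | COCOc1cc(C[C@@H](C)NS(=O)C(C)(C)C)c(C#N)c(OCOC)c1 | intermediate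
27 | (3R)-6,8-bis(methoxymethoxy)-1,3-dimethyl-3,4-dihydroisoquinoline | COCOc1cc(OCOC)c2C(C)=N[C@H](C)Cc2c1 | intermediate
28 | (1R,3R)-6,8-bis(methoxymethoxy)-1,3-dimethyl-1,2,3,4-tetrahydroisoquinoline | COCOc1cc(OCOC)c2[C@@H](C)N[C@H](C)Cc2c1 | intermediate
29 | tert-butyl (1R,3R)-6,8-bis(methoxymethoxy)-1,3-dimethyl-3,4-dihydroisoquinoline-2(1H)-carboxylate | COCOc1cc(OCOC)c2[C@@H](C)N(C(=O)OC(C)(C)C)[C@H](C)Cc2c1 | intermediate
30 | tert-butyl (1R,3R)-5-bromo-6,8-bis(methoxymethoxy)-1,3-dimethyl-3,4-dihydroisoquinoline-2(1H)-carboxylate | COCOc1cc(OCOC)c2[C@@H](C)N(C(=O)OC(C)(C)C)[C@H](C)Cc2c1Br | intermediate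
31 | tert-butyl (1R,3R,5P)-5-[4-(benzyloxy)-5-methoxy-7-methylnaphthalen-1-yl]-6,8-bis(methoxymethoxy)-1,3-dimethyl-3,4-dihydroisoquinoline-2(1H)-carboxylate | COCOc1cc(OCOC)c2[C@@H](C)N(C(=O)OC(C)(C)C)[C@H](C)Cc2c1-c1ccc(OCc2ccccc2)c2c(OC)cc(C)cc12 | intermediate
32 | naphthol B: tert-butyl (1R,3R,5P)-5-(4-hydroxy-5-methoxy-7-methylnaphthalen-1-yl)-6,8-bis(methoxymethoxy)-1,3-dimethyl-3,4-dihydroisoquinoline-2(1H)-carboxylate | COCOc1cc(OCOC)c2[C@@H](C)N(C(=O)OC(C)(C)C)[C@H](C)Cc2c1-c1ccc(O)c2c(OC)cc(C)cc12 | intermediate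
33 | mixed bis(aryloxy)diisopropylsilane (O-5″ of 32)–Si(i-Pr)2–(O-5′ of 22) | COCOc1cc(OCOC)c2[C@@H](C)N(C(=O)OC(C)(C)C)[C@H](C)Cc2c1-c1ccc(O[Si](C(C)C)(C(C)C)Oc2ccc(-c3c(OCOC)cc(OC)c(C(C)=O)c3C[C@@H](C)NC(=O)OC(C)(C)C)c3cc(C)cc(OC)c23)c2c(OC)cc(C)cc12 | intermediate
34 | Si(i-Pr)2-bridged 6′,6″-coupled heterodimer (cyclic silylene diether) | COCOc1cc(OCOC)c2[C@@H](C)N(C(=O)OC(C)(C)C)[C@H](C)Cc2c1-c1cc4c(O[Si](C(C)C)(C(C)C)Oc5c4cc(-c3c(OCOC)cc(OC)c(C(C)=O)c3C[C@@H](C)NC(=O)OC(C)(C)C)c6cc(C)cc(OC)c56)c2c(OC)cc(C)cc12 | intermediate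
35 | protected 6′,6″-binaphthalene-5′,5″-diol heterodimer (Boc-amino ketone half A; N-Boc THIQ half B) | COCOc1cc(OCOC)c2[C@@H](C)N(C(=O)OC(C)(C)C)[C@H](C)Cc2c1-c1cc(-c3cc(-c4c(OCOC)cc(OC)c(C(C)=O)c4C[C@@H](C)NC(=O)OC(C)(C)C)c4cc(C)cc(OC)c4c3O)c(O)c2c(OC)cc(C)cc12 | intermediate
36 | michellamine F | COc1cc(O)c(-c2cc(-c3cc(-c4c(O)cc(O)c5c4C[C@@H](C)N[C@@H]5C)c4cc(C)cc(OC)c4c3O)c(O)c3c(OC)cc(C)cc23)c2c1C(C)=N[C@H](C)C2 | target

## Summary

Total step count: 30.

Longest linear sequence: 15 steps (Steps 1–7, 14–17, 27–30; from 2-bromo-5-hydroxybenzaldehyde).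

Three steps most likely to fail:

1. **Step 28 (proposed new Si-tethered oxidative hetero-coupling; it also relies on the hindered silane assembly in Step 27).** Risks are over-oxidation of the product, intermolecular coupling at C1′/C3′ and tether solvolysis. Fallback (known chemistry): brominate 22 and 32 at C6′ (NBS, ortho to the free naphthol), protect both naphthols as MOM ethers, convert one bromide to the pinacol boronate (Miyaura borylation), join the halves by Pd/SPhos Suzuki–Miyaura cross-coupling, and finish with the Step 30 acid treatment.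

2. **Steps 14 and 25 (hindered Suzuki coupling with no axial control, relying on P/M separation).** Fallback: set the axis before the stereocentres exist, by a ligand-controlled atroposelective Suzuki coupling of 9 with the simple brominated toluate or tolunitrile (brominated 15 or 25) using a P-chiral monophosphine, then run the lateral-lithiation/sulfinimine sequence (imine of the sense that gives 3R) on the enantioenriched biaryl.

3. **Steps 11 and 20 (benzylic lithium addition to an enolisable sulfinyl acetaldimine; yield and diastereoselectivity).** Fallback: take C3 from the chiral pool by Cu-catalysed opening of the D-alaninol-derived cyclic sulfamidate ((R)-N-Boc-4-methyl-1,2,3-oxathiazolidine 2,2-dioxide) with the aryl Grignard of the corresponding 1-bromo-3,5-dialkoxybenzene, then N-acetylation and Bischler–Napieralski ring closure.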